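## The problem

Testudinariol A is a C2-symmetric C30 diol. Each half is a cyclopentanol that carries a tetrahydropyran and an isopropenyl group, and the halves are joined by a CH2–CH2 tether that ends on both sides in an exocyclic trisubstituted alkene at pyran C5. Each half has four stereocentres: three contiguous ones on the cyclopentane (C1 carbinol, C2 bearing the pyran, C5 bearing isopropenyl; hydroxyl cis to isopropenyl, pyran trans to hydroxyl) and pyran C2, whose oxygen is 1,3-syn to the cyclopentanol oxygen. The tether is stereochemically empty, so the ring stereocentres must come from a chiral source, whereas pyran C2 can be set from the cyclopentanol by chelation-controlled reduction of a β-hydroxy ketone. In both alkenes the tether is cis to the O–CH2 carbon (pyran C6) and trans to C4; this geometry must be fixed in an acyclic precursor and must never pass through an allyl cation or a π-allyl metal species. The isopropenyl groups are the most exposed functionality, since a 1,1-disubstituted alkene competes in electrophilic oxidations and dihydroxylations and does not tolerate strong acid, and the β-oxygenated ketones met on the way are prone to β-elimination. The enabling feature is that the five cyclopentane carbons, the isopropenyl group and pyran C2 and C3 form the ten carbons of a 3-oxygenated p-menth-8-ene (menthane C1 = pyran C2, its methyl = pyran C3, C3–O = the cyclopentanol oxygen, C4 = the isopropenyl-bearing carbon). A ring contraction of a chiral-pool cyclohexane can therefore deliver the fully substituted cyclopentane with an acetyl handle.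

## Retrosynthesis

**26 ⇒ 24.** Both pyran O1–C6 bonds are cut. The ring oxygen then comes from the pyran C2 carbinol and the electrophile is a primary allylic carbon, so neither the C2 configuration nor the alkene geometry is touched. Cutting O1–C2 instead would need an inversion at a hindered secondary centre. The hexaol 24 is acyclic between the cyclopentanes. The forward step must activate the two primary allylic hydroxyls selectively in the presence of four secondary ones.

**24 ⇒ 22.** The two pyran C2 carbinols are traced back to ketones. The target has the 1,3-syn relationship, and the free cyclopentanol of 22 sits β to the ketone, so a boron-chelate reduction can set both centres from existing ones. This removes two stereocentres and leaves the tetraol diketone 22.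

**22 ⇒ 21 ⇒ 11 + 19.** Both C3–C4 bonds are cut, between an acetyl methyl and a primary allylic bromide. This splits the molecule into two identical methyl ketones 11 and one achiral C10 dibromide 19 that already carries both alkene geometries. Every hydroxyl is masked as a p-methoxybenzyl ether, so a single oxidative deprotection (21 to 22) frees all four. The forward reaction needs a kinetic methyl enolate that alkylates twice without proton transfer.

**19 ⇒ 18 ⇒ 17 ⇒ 16 ⇒ 15 ⇒ 13 + 2 × 14 (13 from 12).** The tether is taken back to succinaldehyde 13 and two molecules of methyl acrylate 14 through a twofold Baylis–Hillman reaction, one acrylate unit being added at each aldehyde group. The geometry argument decides which arm becomes which. In the bromide 16 the chain is cis to CH2Br and trans to the ester. The bromomethyl carbon must therefore become the O-bearing C6 (ether 17), and the ester carbon must become C4 (reduction to 18, bromination to 19). The opposite assignment would be two steps shorter but gives the wrong alkene isomer.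

**11 ⇒ 9 (through 10).** The cyclopentane C2–C3 bond is cut by reversing a 1,2-shift. In the alkoxide 10 of the cis-diol monomesylate 9, the menthane bond C1–C6 migrates to C2 as mesylate leaves, the ring contracts, and C1 becomes the acetyl carbonyl. This is preferred to building the cyclopentane by cyclisation because all three ring stereocentres are then set beforehand on a conformationally defined cyclohexane. The configuration at the only new centre follows from inversion. The forward reaction requires ring-bond migration only, and no epoxide formation.

**9 ⇒ 8 ⇒ 7 ⇒ 6.** The 1,2-cis-diol with a trans ether at C3 is taken apart oxygen by oxygen. A cis-dihydroxylation of a ring alkene beside the isopropenyl group would be the shortest route. It is not used because OsO4-type reagents favour the unhindered 1,1-disubstituted alkene over a trisubstituted ring alkene that carries an allylic oxygen. Instead the tertiary carbinol of dienol 6 directs epoxidation of the neighbouring ring alkene (7). p-Methoxybenzyl alkoxide then opens the epoxide at C3 with inversion (8). That one step sets C3–O cis to isopropenyl, leaves C2–O cis to C1–O, and installs the protecting group. Mesylation can only occur at the one secondary hydroxyl.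

**6 ⇒ 3 ⇒ 2 ⇒ 1.** The dienol 6 is the allylic alcohol obtained from cis-limonene oxide 3 by selenide opening and selenoxide elimination. Oxide 3 comes from (S)-limonene 1 through the diastereomeric oxide mixture 2. The single stereocentre of 1 is never adjacent to a carbonyl before the key step, so it cannot epimerise.

## Roads not taken

**Alternative 1:** The cut is at both pyran C2–C3 bonds. Two molecules of the cyclopentylmethyl carbamate A1 would be lithiated next to oxygen in the presence of a chiral diamine. They would capture the bis(boronate) A2, each primary alkyl group would migrate from boron to carbon, and oxidation would give the diol A3.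
- Merits: the pyran C2 configuration is set by the reagent in the bond-forming step. No ketone appears, so there is no β-elimination risk and no separate reduction.
- Weak points: A1 still needs the three contiguous cyclopentane stereocentres, which this cut does not supply. The lithiated carbon is next to a branched ring carbon with a silyloxy neighbour, so lithiation rate and match/mismatch with the diamine are open. Both ends of A2 must react, which costs excess lithiated fragment. A2 needs the same alkene geometry work as 19.
- Comparison: for the pyran C2 centre this road is better, because its control does not depend on the substrate. The chosen plan sets against it a dependable chelation-controlled reduction, and a fragment (11) that arrives from the ring contraction with the correct carbon count. A1 would need a one-carbon degradation of that same material.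

**Alternative 2:** The cut is at both pyran C4–C5 bonds. The diiodide A4 would undergo twofold iodine–lithium exchange, and each primary alkyllithium would add 6-exo-dig and syn across its propargylic-ether alkyne. Protonation would give the bis(silyl ether) A5.
- Merits: both pyrans and both alkene geometries are formed in one operation by a stereospecific syn addition. A4 is assembled by simple etherifications, and one deprotection finishes the synthesis.
- Weak points: six-membered carbolithiation onto an unactivated dialkyl alkyne is slow. Proton transfer from the propargylic O–CH2 groups competes. Both ends must cyclise. The pyran C2 carbinols and the cyclopentane stereocentres must be made beforehand by other means.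
- Comparison: in endgame step count this road is clearly shorter than the chosen one, which needs four steps from fragment union to the target and a six-step tether. The chosen plan sets against it that each of its endgame steps is a standard reaction for its substrate class.

**Alternative 3:** The cut is at both bonds between cyclopentane C2 and pyran C2. Two (E)-enol borinates of the cyclopentanone A6 would add to the dialdehyde A7 to give the bis(anti-aldol) adduct A8.
- Merits: two C–C bonds and four stereocentres are made in one step, and the cyclic enolate geometry guarantees the anti relationship.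
- Weak points: the stereocentre of A6 is both α to the carbonyl and allylic, so enolisation toward it racemises the material and moves the alkene into conjugation. Facial selectivity relies on 1,3-induction from the isopropenyl group across a flat enolate. The ring ketone of A8 must still be reduced with the hydroxyl cis to isopropenyl.
- Comparison: this road is the most convergent and builds stereocentres rather than importing them. The chosen plan sets against it configurational security: all ring stereocentres are fixed on a stable cyclohexane before contraction, and the one epimerisable centre of 11 is formed in its thermodynamically preferred trans arrangement.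

Key step: step 7

Remark: cis and trans for the limonene oxides refer to the methyl/isopropenyl relationship; in the cis oxide 3 the epoxide oxygen is therefore trans to the isopropenyl group.

## Route

**Step 1**
Reactants: 1 (S)-(−)-limonene
Product: 2 (4S)-limonene 1,2-oxide (mixture of cis and trans diastereomers)
Conditions: mCPBA, NaHCO3, CH2Cl2, 0 °C
Reagents that add atoms: 3-chloroperoxybenzoic acid, OOC(=O)c1cccc(Cl)c1
Why: Prilezhaev epoxidation; the trisubstituted ring alkene is the more electron-rich and should react before the isopropenyl group, and with no facial bias both epoxide diastereomers are expected in similar amounts.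

**Step 2**
Reactants: 2 (4S)-limonene 1,2-oxide (mixture)
Product: 3 cis-limonene oxide, (1S,2R,4S)
Conditions: pyrrolidine, H2O, reflux; dilute acid wash; distillation
Reagents that add atoms: none
Why: Kinetic separation based on the Fürst–Plattner rule; only the trans oxide can be opened at the secondary C2 through a trans-diaxial transition state with isopropenyl equatorial, so the amine should consume it and leave the cis oxide 3.

**Step 3**
Reactants: 3 cis-limonene oxide
Product: 6 (1S,4S)-1-methyl-4-(prop-1-en-2-yl)cyclohex-2-en-1-ol, via hydroxy selenide 4 (not isolated), via selenoxide 5 (not isolated)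
Conditions: (PhSe)2, NaBH4, EtOH, reflux; then H2O2 (30%), THF, 0 °C to rt
Reagents that add atoms: none
Why: Epoxide-to-allylic-alcohol conversion by selenide opening and selenoxide syn-elimination; the selenolate can attack only the secondary C2 (SN2), so the tertiary C1–O bond and its configuration are kept, and the selenoxide can eliminate only toward C3 because C1 has no hydrogen.

**Step 4**
Reactants: 6 (1S,4S)-dienol
Product: 7 (1R,2S,5R,6R)-2-methyl-5-(prop-1-en-2-yl)-7-oxabicyclo[4.1.0]heptan-2-ol (epoxide cis to the hydroxyl, trans to isopropenyl)
Conditions: VO(acac)2 (cat.), t-BuOOH, CH2Cl2, 0 °C to rt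
Reagents that add atoms: tert-butyl hydroperoxide, CC(C)(C)OO
Why: Hydroxyl-directed epoxidation; the allylic alkoxide binds vanadium and oxygen is delivered syn to the hydroxyl, which is also the face anti to isopropenyl, and the unbound isopropenyl alkene should not react.

**Step 5**
Reactants: 7 syn-epoxy alcohol
Product: 8 (1S,2R,3S,4R)-3-[(4-methoxyphenyl)methoxy]-1-methyl-4-(prop-1-en-2-yl)cyclohexane-1,2-diol
Conditions: PMBOH (excess), NaH, DMPU, 90 °C
Reagents that add atoms: 4-methoxybenzyl alcohol, COc1ccc(CO)cc1
Why: SN2 opening of a 2,3-epoxy alcohol by alkoxide; attack should occur at C3 with inversion because C2 is neopentyl-like and flanked by the C1 alkoxide, and the cis alkoxide cannot undergo epoxide migration; this sets C3–O cis to isopropenyl and leaves C2–O cis to C1–O.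

**Step 6**
Reactants: 8 diol
Product: 9 (1R,2S,5R,6S)-2-hydroxy-6-[(4-methoxyphenyl)methoxy]-2-methyl-5-(prop-1-en-2-yl)cyclohexyl methanesulfonate (1,2-cis diol monomesylate; mesylate trans to the ether; ether cis to isopropenyl)
Conditions: MsCl, pyridine, DMAP (cat.), CH2Cl2, 0 °C
Reagents that add atoms: methanesulfonyl chloride, CS(=O)(=O)Cl
Why: Selective sulfonylation of the only secondary hydroxyl; the tertiary hydroxyl should not react under these conditions.

**Step 7**
Reactants: 9 cis-diol monomesylate
Product: 11 1-[(1S,2S,3R)-2-[(4-methoxyphenyl)methoxy]-3-(prop-1-en-2-yl)cyclopentyl]ethan-1-one, via potassium alkoxide 10 (not isolated)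
Conditions: KOtBu (1.05 equiv), THF, −20 to 0 °C
Reagents that add atoms: none
Why: KOtBu converts the tertiary hydroxyl into alkoxide 10, whose oxygen pushes the ring bond C1–C6 onto C2 as mesylate leaves; the closest known reaction type is the base-induced semipinacol ring contraction of cyclic cis-1,2-diol monosulfonates that carry a tertiary carbinol. The cyclopentane is closed by this 1,2-alkyl shift (menthane C6 to C2, the cyclopentane C2–C3 bond), not by a cyclisation, and menthane C1 is released as the acetyl carbonyl. The one new stereocentre, cyclopentane C2, is set by stereospecific inversion at the mesylate carbon: the migrating carbon enters anti to the leaving group, so the acetyl group ends trans to the p-methoxybenzyloxy group, while that centre and the isopropenyl-bearing carbon are untouched. The step needs migration of the ring bond C1–C6 and not of methyl, hydride or the C3–C4 bond: in the favoured chair (mesylate and ether equatorial, isopropenyl and alkoxide axial; the other chair has a methyl/ether 1,3-diaxial clash) only ring bonds are antiperiplanar to the C–OMs bond, and only C1–C6 is driven by an alkoxide. The cis alkoxide cannot displace the mesylate to form an epoxide, the equatorial mesylate has no antiperiplanar hydrogen for E2, and the ether oxygen at C3 is a far weaker donor than the alkoxide. The base is consumed as potassium methanesulfonate, so none should remain to enolise 11 toward β-elimination, and the trans arrangement formed is also the thermodynamically preferred one.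

**Step 8**
Reactants: 12 2,5-dimethoxytetrahydrofuran
Product: 13 succinaldehyde
Conditions: H2O, 90 °C; MeOH distilled off; used fresh
Reagents that add atoms: water, O
Why: Hydrolysis of the cyclic bis-acetal; the dialdehyde is used at once to limit oligomerisation.

**Step 9**
Reactants: 13 succinaldehyde; 14 methyl acrylate (3 equiv)
Product: 15 dimethyl 2,2′-(1,4-dihydroxybutane-1,4-diyl)bis(prop-2-enoate) (= dimethyl 3,6-dihydroxy-2,7-dimethylideneoctanedioate; diastereomer mixture)
Conditions: DABCO (cat.), 1,4-dioxane/H2O (1:1), rt
Reagents that add atoms: none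
Why: A twofold Baylis–Hillman reaction in which each aldehyde group of 13 takes up one molecule of 14 through its DABCO-derived zwitterionic enolate, so that two molecules of 14 are built into 15 (C4H6O2 + 2 C4H6O2 = C12H18O6) and the surplus acrylate only keeps the second addition fast; the aqueous medium accelerates the addition to aliphatic aldehydes, and the carbinol stereocentres are removed in the next step.

**Step 10**
Reactants: 15 bis(Baylis–Hillman) adduct
Product: 16 dimethyl (2Z,6Z)-2,7-bis(bromomethyl)octa-2,6-dienedioate
Conditions: NBS, Me2S, CH2Cl2, 0 °C to rt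
Reagents that add atoms: N-bromosuccinimide, O=C1CCC(=O)N1Br
Why: SN2′ bromination of the allylic alcohols through alkoxysulfonium salts; the trisubstituted enoate should form with the chain trans to the ester and cis to CH2Br, which is the geometry required later.

**Step 11**
Reactants: 16 bis(allylic bromide) diester
Product: 17 dimethyl (2E,6E)-2,7-bis{[(4-methoxyphenyl)methoxy]methyl}octa-2,6-dienedioate
Conditions: PMBOH, NaH, THF, −20 to 0 °C
Reagents that add atoms: 4-methoxybenzyl alcohol, COc1ccc(CO)cc1
Why: Williamson etherification by direct SN2 at the primary allylic bromide, which keeps the alkene geometry; a hard alkoxide should prefer this to conjugate addition–elimination, and any ester exchange is harmless because the esters are reduced next.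

**Step 12**
Reactants: 17 bis(ether) diester
Product: 18 (2Z,6Z)-2,7-bis{[(4-methoxyphenyl)methoxy]methyl}octa-2,6-diene-1,8-diol
Conditions: i-Bu2AlH, CH2Cl2, −78 to −20 °C; aqueous potassium sodium tartrate (KNaC4H4O6) work-up
Reagents that add atoms: none
Why: 1,2-Reduction of the α,β-unsaturated esters to the allylic alcohols; the alkene and the ethers are not affected.

**Step 13**
Reactants: 18 diol
Product: 19 (2E,6E)-1,8-dibromo-2,7-bis{[(4-methoxyphenyl)methoxy]methyl}octa-2,6-diene
Conditions: CBr4, PPh3, CH2Cl2, 0 °C
Reagents that add atoms: carbon tetrabromide, BrC(Br)(Br)Br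
Why: Appel bromination; SN2 at the primary allylic carbon should proceed without allylic transposition, so the chain stays trans to CH2Br and cis to the ether arm.

**Step 14**
Reactants: 11 methyl ketone (2.3 equiv); 19 dibromide
Product: 21 (4Z,8Z)-4,9-bis{[(4-methoxyphenyl)methoxy]methyl}-1,12-bis[(1S,2S,3R)-2-[(4-methoxyphenyl)methoxy]-3-(prop-1-en-2-yl)cyclopentyl]dodeca-4,8-diene-1,12-dione, via lithium enolate 20 (not isolated)
Conditions: LiN(i-Pr)2, THF, −78 °C; then 19, DMPU, −78 to −40 °C
Reagents that add atoms: none
Why: Kinetic deprotonation at the methyl group and twofold C-alkylation by the primary allylic bromides; the methyl enolate cannot expel the β-alkoxide, and the low temperature should suppress proton transfer to the ring α-carbon; surplus 11 is recovered.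

**Step 15**
Reactants: 21 tetrakis(PMB ether) diketone
Product: 22 (4Z,8Z)-4,9-bis(hydroxymethyl)-1,12-bis[(1S,2S,3R)-2-hydroxy-3-(prop-1-en-2-yl)cyclopentyl]dodeca-4,8-diene-1,12-dione
Conditions: DDQ, CH2Cl2/pH 7 buffer, 0 °C
Reagents that add atoms: none
Why: Oxidative cleavage of all four p-methoxybenzyl ethers (benzylic hydride abstraction, hydrolysis of the oxocarbenium ion); the buffered, cold conditions should spare the alkenes and the freed allylic alcohols.

**Step 16**
Reactants: 22 tetraol diketone
Product: 24 (1R,4Z,8Z,12R)-4,9-bis(hydroxymethyl)-1,12-bis[(1R,2S,3R)-2-hydroxy-3-(prop-1-en-2-yl)cyclopentyl]dodeca-4,8-diene-1,12-diol, via bis(diethylboron) chelate 23 (not isolated)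
Conditions: Et2BOMe, THF/MeOH (4:1), −78 °C; NaBH4; then repeated evaporation from MeOH
Reagents that add atoms: none
Why: Narasaka–Prasad reduction; boron bridges the cyclopentanol oxygen and the ketone in a six-membered chelate trans-fused to the cyclopentane, and external hydride attacks axially to give the 1,3-syn diol, which is the (R) configuration needed at pyran C2.

**Step 17**
Reactants: 24 hexaol
Product: 26 testudinariol A, via bis(arenesulfonate) 25 (not isolated)
Conditions: NaH, 1-(2,4,6-triisopropylbenzenesulfonyl)imidazole, THF, 0 °C to rt
Reagents that add atoms: none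
Why: One-flask selective sulfonylation of the two primary allylic alkoxides by a bulky sulfonyl donor, then twofold intramolecular Williamson etherification (6-exo-tet); the oxygen nucleophile keeps the pyran C2 configuration and the SN2 displacement leaves the alkene geometry unchanged.

## Compound list

1 | (S)-(−)-limonene | C=C(C)[C@H]1CCC(C)=CC1 | starting material
2 | (4S)-limonene 1,2-oxide, cis/trans mixture | C=C(C)[C@H]1CCC2(C)OC2C1 | intermediate
3 | cis-limonene oxide, (1S,2R,4S) | C=C(C)[C@H]1CC[C@]2(C)O[C@@H]2C1 | intermediate
4 | (1S,2S,4S)-1-methyl-2-(phenylselanyl)-4-(prop-1-en-2-yl)cyclohexan-1-ol | C=C(C)[C@H]1CC[C@](C)(O)[C@@H]([Se]c2ccccc2)C1 | intermediate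
5 | selenoxide of 4 (selenium configuration undefined) | C=C(C)[C@H]1CC[C@](C)(O)[C@@H]([Se](=O)c2ccccc2)C1 | intermediate
6 | (1S,4S)-1-methyl-4-(prop-1-en-2-yl)cyclohex-2-en-1-ol | C=C(C)[C@H]1CC[C@](C)(O)C=C1 | intermediate
7 | (1R,2S,5R,6R)-2-methyl-5-(prop-1-en-2-yl)-7-oxabicyclo[4.1.0]heptan-2-ol | C=C(C)[C@H]1CC[C@](C)(O)[C@@H]2O[C@H]12 | intermediate
8 | (1S,2R,3S,4R)-3-[(4-methoxyphenyl)methoxy]-1-methyl-4-(prop-1-en-2-yl)cyclohexane-1,2-diol | C=C(C)[C@H]1CC[C@](C)(O)[C@H](O)[C@H]1OCc1ccc(OC)cc1 | intermediate
9 | (1R,2S,5R,6S)-2-hydroxy-6-[(4-methoxyphenyl)methoxy]-2-methyl-5-(prop-1-en-2-yl)cyclohexyl methanesulfonate | C=C(C)[C@H]1CC[C@](C)(O)[C@H](OS(C)(=O)=O)[C@H]1OCc1ccc(OC)cc1 | intermediate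
10 | potassium alkoxide of 9 | C=C(C)[C@H]1CC[C@](C)([O-])[C@H](OS(C)(=O)=O)[C@H]1OCc1ccc(OC)cc1.[K+] | intermediate
11 | 1-[(1S,2S,3R)-2-[(4-methoxyphenyl)methoxy]-3-(prop-1-en-2-yl)cyclopentyl]ethan-1-one | C=C(C)[C@H]1CC[C@H](C(C)=O)[C@H]1OCc1ccc(OC)cc1 | intermediate
12 | 2,5-dimethoxytetrahydrofuran | COC1CCC(OC)O1 | starting material
13 | succinaldehyde | O=CCCC=O | intermediate
14 | methyl acrylate | C=CC(=O)OC | starting material
15 | dimethyl 2,2′-(1,4-dihydroxybutane-1,4-diyl)bis(prop-2-enoate) (= dimethyl 3,6-dihydroxy-2,7-dimethylideneoctanedioate; diastereomer mixture) | COC(=O)C(=C)C(O)CCC(O)C(=C)C(=O)OC | intermediate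
16 | dimethyl (2Z,6Z)-2,7-bis(bromomethyl)octa-2,6-dienedioate | BrC/C(C(=O)OC)=C\CC/C=C(\CBr)C(=O)OC | intermediate
17 | dimethyl (2E,6E)-2,7-bis{[(4-methoxyphenyl)methoxy]methyl}octa-2,6-dienedioate | COc1ccc(COC/C(C(=O)OC)=C\CC/C=C(\COCc2ccc(OC)cc2)C(=O)OC)cc1 | intermediate
18 | (2Z,6Z)-2,7-bis{[(4-methoxyphenyl)methoxy]methyl}octa-2,6-diene-1,8-diol | COc1ccc(COC/C(CO)=C\CC/C=C(\COCc2ccc(OC)cc2)CO)cc1 | intermediate
19 | (2E,6E)-1,8-dibromo-2,7-bis{[(4-methoxyphenyl)methoxy]methyl}octa-2,6-diene | COc1ccc(COC/C(CBr)=C\CC/C=C(\COCc2ccc(OC)cc2)CBr)cc1 | intermediate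
20 | lithium enolate of 11 (methyl side) | C=C(C)[C@H]1CC[C@H](C(=C)O[Li])[C@H]1OCc1ccc(OC)cc1 | intermediate
21 | (4Z,8Z)-4,9-bis{[(4-methoxyphenyl)methoxy]methyl}-1,12-bis[(1S,2S,3R)-2-[(4-methoxyphenyl)methoxy]-3-(prop-1-en-2-yl)cyclopentyl]dodeca-4,8-diene-1,12-dione | C=C(C)[C@H]1CC[C@H](C(=O)CC/C(COCc2ccc(OC)cc2)=C/CC/C=C(\COCc3ccc(OC)cc3)CCC(=O)[C@H]4CC[C@H](C(=C)C)[C@@H]4OCc5ccc(OC)cc5)[C@H]1OCc6ccc(OC)cc6 | intermediate
22 | (4Z,8Z)-4,9-bis(hydroxymethyl)-1,12-bis[(1S,2S,3R)-2-hydroxy-3-(prop-1-en-2-yl)cyclopentyl]dodeca-4,8-diene-1,12-dione | C=C(C)[C@H]1CC[C@H](C(=O)CC/C(CO)=C/CC/C=C(\CO)CCC(=O)[C@H]2CC[C@H](C(=C)C)[C@@H]2O)[C@H]1O | intermediate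
23 | bis(diethylborinate) of 22 at the cyclopentanol oxygens (boron chelated to the ketones) | C=C(C)[C@H]1CC[C@H](C(=O)CC/C(CO)=C/CC/C=C(\CO)CCC(=O)[C@H]2CC[C@H](C(=C)C)[C@@H]2OB(CC)CC)[C@H]1OB(CC)CC | intermediate
24 | (1R,4Z,8Z,12R)-4,9-bis(hydroxymethyl)-1,12-bis[(1R,2S,3R)-2-hydroxy-3-(prop-1-en-2-yl)cyclopentyl]dodeca-4,8-diene-1,12-diol | C=C(C)[C@H]1CC[C@H]([C@H](O)CC/C(CO)=C/CC/C=C(\CO)CC[C@@H](O)[C@H]2CC[C@H](C(=C)C)[C@@H]2O)[C@H]1O | intermediate
25 | bis(2,4,6-triisopropylbenzenesulfonate) of 24 at the primary allylic oxygens | C=C(C)[C@H]1CC[C@H]([C@H](O)CC/C(COS(=O)(=O)c2c(C(C)C)cc(C(C)C)cc2C(C)C)=C/CC/C=C(\COS(=O)(=O)c3c(C(C)C)cc(C(C)C)cc3C(C)C)CC[C@@H](O)[C@H]4CC[C@H](C(=C)C)[C@@H]4O)[C@H]1O | intermediate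
26 | testudinariol A | C=C(C)[C@H]1CC[C@H]([C@H]2CC/C(=C/CC/C=C3/CC[C@H]([C@H]4CC[C@H](C(=C)C)[C@@H]4O)OC3)CO2)[C@H]1O | target

## Step count and least certain steps

Total: 17 steps. Longest linear sequence: 11 steps (steps 1–7 and 14–17); the tether 19 takes 6 steps (steps 8–13).

**Step 7 (key step).** The most likely failure is loss of p-methoxybenzyl alkoxide from the new β-alkoxy ketone by enolisation toward the ring carbon, if base is in excess or the mixture warms; the alternative migration of the C3–C4 bond is a lesser risk. The fallback sets out from 9 and returns at 11. It runs the 1,2-shift on an aluminium alkoxide without free base (Et3Al, CH2Cl2, −78 °C) and adds i-Bu2AlH to the same flask, so that the ketone is trapped as the secondary alcohol F1, which cannot eliminate. Oxidation of F1 with Dess–Martin periodinane then gives 11. This reductive organoaluminium variant of the pinacol-type rearrangement of β-mesyloxy alcohols is known chemistry.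

**Step 3.** The selenolate must attack C2 of the cis oxide through the less favoured, non-diaxial transition state, so the opening may be slow and incomplete. The fallback sets out from 1 and returns at 6. Sensitised photooxygenation of 1 (Schenck ene reaction, singlet oxygen, tetraphenylporphyrin as sensitiser, CH2Cl2) gives a mixture of allylic hydroperoxides that includes the tertiary hydroperoxide F2. Reduction with PPh3 and chromatographic separation from the C1 epimer and the regioisomeric alcohols gives 6. This is less selective but independent of epoxide reactivity.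

**Step 5.** The incoming alkoxide at C3 meets a 1,3-diaxial interaction with the axial methyl group, so the opening may be sluggish; at higher temperature, base-induced isomerisation of the epoxide or attack at C2 may intervene. The fallback sets out from 7 and returns at 8. Acid-catalysed hydrolysis (HClO4, THF/H2O), with water as a small nucleophile and the same C3 preference, gives the triol F3. Only the cis-1,2-diol of F3 forms an acetonide (2,2-dimethoxypropane, PPTS), giving F4. The remaining C3 hydroxyl is etherified (NaH, PMBCl, DMF) to F5, and mild aqueous acetic acid removes the acetonide to give 8.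

**Step 9.** Succinaldehyde may oligomerise by aldol reaction under the amine catalyst, and the mono-adduct may close to a lactol that slows the second addition. The fallback sets out from 13 and returns at 17, bypassing 15 and 16. The phosphonate F6 is made by conjugate addition of sodium 4-methoxybenzyl alkoxide to trimethyl 2-phosphonoacrylate, and its sodium salt is used as it forms (tandem conjugate addition–olefination). A twofold Horner–Wadsworth–Emmons reaction of 13 with this salt in THF should give mainly the (E,E)-diester 17 directly, since α-substituted phosphonoacetates place the aldehyde chain trans to the ester.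

**Step 14.** Proton transfer between the product ketone and the enolate may cause over-alkylation or scrambling of the enolate position; O-alkylation and an incomplete second alkylation are further risks. The fallback sets out from 11 and returns at 21. Ketone 11 is converted into its N,N-dimethylhydrazone F7. Metalation with LiN(i-Pr)2 occurs at the methyl group, and the aza-enolate is alkylated twice by 19 to give the bis(hydrazone) F8. Hydrolysis with aqueous CuCl2 at pH 7 releases 21.

**Step 17.** Sulfonylation may spill over to the secondary hydroxyls, and imidazolide may substitute the allylic sulfonate intermolecularly. The fallback sets out from 22 and returns at 26, so the activation is moved ahead of the reduction. The primary allylic hydroxyls of 22 are converted selectively into chlorides (MsCl, LiCl, 2,4,6-collidine, DMF, 0 °C) to give F9. The same boron-chelate reduction as in step 16 gives the bis(allylic chloride) tetraol F10. KOtBu in THF then closes both pyrans to 26 without any activating agent being present alongside the secondary hydroxyls.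

## Further compounds

F1 | step 7 | 1-[2-[(4-methoxyphenyl)methoxy]-3-(prop-1-en-2-yl)cyclopentyl]ethan-1-ol, ring configuration as in 11, either carbinol epimer | C=C(C)[C@H]1CC[C@H](C(C)O)[C@H]1OCc1ccc(OC)cc1
F2 | step 3 | (1S,4S)-1-hydroperoxy-1-methyl-4-(prop-1-en-2-yl)cyclohex-2-ene | C=C(C)[C@H]1CC[C@](C)(OO)C=C1
F3 | step 5 | (1S,2R,3S,4R)-1-methyl-4-(prop-1-en-2-yl)cyclohexane-1,2,3-triol | C=C(C)[C@H]1CC[C@](C)(O)[C@H](O)[C@H]1O
F4 | step 5 | 1,2-O-isopropylidene derivative of F3 (C3 hydroxyl free) | C=C(C)[C@H]1CC[C@]2(C)OC(C)(C)O[C@@H]2[C@H]1O
F5 | step 5 | 3-O-(4-methoxybenzyl) ether of F4 | C=C(C)[C@H]1CC[C@]2(C)OC(C)(C)O[C@@H]2[C@H]1OCc1ccc(OC)cc1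
F6 | step 9 | methyl 2-(dimethoxyphosphoryl)-3-[(4-methoxyphenyl)methoxy]propanoate | COC(=O)C(COCc1ccc(OC)cc1)P(=O)(OC)OC
F7 | step 14 | N,N-dimethylhydrazone of 11 | C=C(C)[C@H]1CC[C@H](C(C)=NN(C)C)[C@H]1OCc1ccc(OC)cc1
F8 | step 14 | bis(N,N-dimethylhydrazone) of 21 | C=C(C)[C@H]1CC[C@H](C(=NN(C)C)CC/C(COCc2ccc(OC)cc2)=C/CC/C=C(\COCc3ccc(OC)cc3)CCC(=NN(C)C)[C@H]4CC[C@H](C(=C)C)[C@@H]4OCc5ccc(OC)cc5)[C@H]1OCc6ccc(OC)cc6
F9 | step 17 | (4Z,8Z)-4,9-bis(chloromethyl)-1,12-bis[2-hydroxy-3-(prop-1-en-2-yl)cyclopentyl]dodeca-4,8-diene-1,12-dione, ring configuration as in 22 | C=C(C)[C@H]1CC[C@H](C(=O)CC/C(CCl)=C/CC/C=C(\CCl)CCC(=O)[C@H]2CC[C@H](C(=C)C)[C@@H]2O)[C@H]1O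
F10 | step 17 | (4Z,8Z)-4,9-bis(chloromethyl)-1,12-bis[2-hydroxy-3-(prop-1-en-2-yl)cyclopentyl]dodeca-4,8-diene-1,12-diol, configuration as in 24 | C=C(C)[C@H]1CC[C@H]([C@H](O)CC/C(CCl)=C/CC/C=C(\CCl)CC[C@@H](O)[C@H]2CC[C@H](C(=C)C)[C@@H]2O)[C@H]1O
A1 | alternative 1 | [2-(tert-butyldimethylsilyloxy)-3-(prop-1-en-2-yl)cyclopentyl]methyl N,N-diisopropylcarbamate, ring configuration as in the target | C=C(C)[C@H]1CC[C@H](COC(=O)N(C(C)C)C(C)C)[C@H]1O[Si](C)(C)C(C)(C)C
A2 | alternative 1 | C10 bis(pinacol boronate) with two (4-methoxybenzyloxy)methyl branches | CC1(C)OB(CC/C(COCc2ccc(OC)cc2)=C/CC/C=C(\COCc3ccc(OC)cc3)CCB4OC(C)(C)C(C)(C)O4)OC1(C)C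
A3 | alternative 1 | C2-symmetric (R,R)-diol, cyclopentanols as TBS ethers, O-methylene groups as PMB ethers | C=C(C)[C@H]1CC[C@H]([C@H](O)CC/C(=C/CC/C=C(COCc2ccc(OC)cc2)/CC[C@@H](O)[C@H]2CC[C@H](C(=C)C)[C@@H]2O[Si](C)(C)C(C)(C)C)COCc2ccc(OC)cc2)[C@H]1O[Si](C)(C)C(C)(C)C
A4 | alternative 2 | linear diyne diether diiodide | C=C(C)[C@H]1CC[C@H]([C@@H](CCI)OCC#CCCC#CCO[C@H](CCI)[C@H]2CC[C@H](C(=C)C)[C@@H]2O[Si](C)(C)C(C)(C)C)[C@H]1O[Si](C)(C)C(C)(C)C
A5 | alternative 2 | testudinariol A bis(TBS ether) | C=C(C)[C@H]1CC[C@H]([C@H]2CC/C(=C/CC/C=C3/CC[C@H]([C@H]4CC[C@H](C(=C)C)[C@@H]4O[Si](C)(C)C(C)(C)C)OC3)CO2)[C@H]1O[Si](C)(C)C(C)(C)C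
A6 | alternative 3 | (R)-2-(prop-1-en-2-yl)cyclopentan-1-one | C=C(C)[C@H]1CCCC1=O
A7 | alternative 3 | (4Z,8Z)-4,9-bis{[(4-methoxyphenyl)methoxy]methyl}dodeca-4,8-dienedial | O=CCC/C(COCc1ccc(OC)cc1)=C/CC/C=C(\COCc1ccc(OC)cc1)CCC=O
A8 | alternative 3 | C2-symmetric bis(anti-aldol) adduct, bis(β-hydroxy ketone) | C=C(C)[C@H]1CC[C@H]([C@H](O)CC/C(=C/CC/C=C(COCc2ccc(OC)cc2)/CC[C@@H](O)[C@H]2CC[C@H](C(=C)C)C2=O)COCc2ccc(OC)cc2)C1=O
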